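The trap in repeating this run is the clean curve of the starting material: it tempts me to extend it past what the coupling partner can pay for.

| setting | oak | elm | Tuesday's | Friday's |
|---|---|---|---|---|
| starting material | 0.40 M | 0.40 M | 0.40 M | 0.40 M |
| coupling partner | 0.32 M | 0.32 M | 0.320 M | 0.320 M |
| initiator | 5.2 mM | 12 mM | 4.0 mM | 8.0 mM |
| remark | run made earlier | run made earlier |  |  |
| time |  |  | 15 min | 15 min |

| run | time / min | starting material / % | first chain carrier / % | product / % |
|---|---|---|---|---|
| oak | 0.667 | 95.0 | 0.2 | 4.9 |
| oak | 2.00 | 85.4 | 0.7 | 14.9 |
| oak | 4.00 | 73.5 | 0.1 | 27.0 |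
| oak | 5.00 | 68.3 | 0.2 | 32.0 |
| oak | 8.00 | 55.1 | 0 | 45.1 |
| elm | 1.50 | 83.4 | 0.8 | 17.4 |
| elm | 3.00 | 69.8 | 0.6 | 30.6 |
| elm | 5.00 | 56.1 | 0 | 45.2 |
| elm | 6.00 | 49.4 | 0.1 | 51.5 |
| elm | 8.00 | 39.1 | 0 | 59.6 |

(standard deviation of a reading: 0.5 percentage points)



1. which of these there is most of at the end, counted by the starting material in it, Tuesday's (first chain carrier / starting material / product)
2. which of these there is most of at the end, counted by the starting material in it, Friday's (first chain carrier / starting material / product)
3. amount of the one of these that there is most of at the end, in percent of the starting material charged, Tuesday's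
4. amount of the one of these that there is most of at the end, in percent of the starting material charged, Friday's

The first chain carrier reads at most 0.8 %, so I count the starting material lost as product. My bench rule is first-order loss with rate constant k, read at each run's last reading. I freeze k/√N, where N is the initiator concentration.

oak: k = ln(charged/left)/t = 0.0745 min⁻¹

elm: k = 0.117 min⁻¹

elm over oak: 1.57 read, against 1.52 from the square root of N

That is close enough for me, so I scale oak's k by √N and take the product as what exp(−kt) does not leave.

Tuesday's: k = 0.0653 min⁻¹, product 62.5 %

Friday's: k = 0.0924 min⁻¹, product 75.0 %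

But I assume each product takes up one coupling partner, and the partner is charged below the starting material, so it is the limiting reagent. My border is this ratio:

C = 80.0 %

C is the partner ceiling: the product the partner charge pays for, as a share of the starting material charged. I do not extend the first-order rule past it. Tuesday's reckoned product is 0.781 of C and Friday's is 0.938 of C, so Friday's is the flask where I watch the partner.

The forecast names product for both flasks, with 62 % (58 % to 66 %) for Tuesday's and 74 % (70 % to 78 %) for Friday's, the latter a little under mine, and it warns that “the estimate could fall slightly short”.

Tuesday's gives product at 59.2 %, with starting material at 40.8 %. Friday's gives product at 70.3 %, with starting material at 29.6 %.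

    initiator → 2 initiating radical (k = 9.00 × 10⁻⁴ s⁻¹)
    starting material + initiating radical → capped initiator + first chain carrier (k = 81000 L mol⁻¹ s⁻¹)
    coupling partner + first chain carrier → product + second chain carrier (k = 1900 L mol⁻¹ s⁻¹)
    starting material + second chain carrier → by-product + first chain carrier (k = 1400 L mol⁻¹ s⁻¹)
    2 second chain carrier → ended chains (k = 5.00 × 10⁶ L mol⁻¹ s⁻¹)
    coupling partner → decomposed reagent (k = 4.00 × 10⁻⁴ s⁻¹)

Friday's coupling partner stands at 0 % at the end, and 0.0389 M is decomposed reagent. C less that amount, counted against the starting material charged, is 70.3 %, beside the 70.3 % of product. The neighbouring flask is Friday's with 0.19 M of coupling partner. There C is 47.5 %, below my first-order 75.0 %. Less its 0.0121 M of decomposed reagent, C is 44.5 %. That flask gives 44.5 % of product with coupling partner at 0 %, and starting material leads at 54 %.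

Readings and results come from a simulation on assumed constants; scatter was added.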